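The numbers in the tables were generated by integration for an exercise; scatter was added.

Keep the amber charge and read it at 14 min, but reckon first what it should give. With 130 mM of J against 600 mM of X, J is the limiting reagent, and Q cannot pass 21.7% of the X charged.

| flask | X | J | time |
|---|---|---|---|
| ochre | 200 mM | 400 mM |  |
| teal | 100 mM | 400 mM |  |
| blue | 200 mM | 200 mM |  |
| amber | 600 mM | 130 mM | 14 min |

| run | time / min | [Q] / mM |
|---|---|---|
| ochre run | 1.1 | 3.5 |
| ochre run | 3.2 | 32.5 |
| ochre run | 6.2 | 67.2 |
| ochre run | 9.8 | 101.8 |
| ochre run | 14 | 133.4 |
| teal run | 1.1 | 3.2 |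
| teal run | 3.2 | 18.1 |
| teal run | 6.2 | 39.8 |
| teal run | 9.8 | 63.6 |
| teal run | 14 | 75.2 |
| blue run | 1.1 | 4.2 |
| blue run | 3.2 | 17.0 |
| blue run | 6.2 | 37.1 |
| blue run | 9.8 | 58.0 |
| blue run | 14 | 72.4 |

(standard deviation of a reading: 2 mM)

- Overall: X + J -> Q.
- Constant volume, constant temperature.
- Readings of a species count what is bound in complexes too.
- An order is taken over about fifteen percent of the charge, up and down.

- order of the initial rate in [X], near the charge of the ochre run, the rate being that where two percent of its X are Q (one fixed amount of Q, the same in the runs compared)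
- order of the initial rate in [J], near the charge of the ochre run, the rate being that where two percent of its X are Q
- Q in the amber run at 14 min, as a share of the X charged

The first readings are too small to use: at 1.1 min, the blue run reads 4.2 mM of Q with a scatter of 2 mM. So interpolate the quarter time, when Q reaches a quarter of the X charged: 4.71 min in ochre, 4.15 min in teal, 8.42 min in blue. As orders averaged over that span, these read 0.818 in X and 0.838 in J, and I take them for the orders asked.

The quarter time multiplied by the J charged, averaged over the ochre, teal and blue runs, is 105 M·s; call this the quarter product. Dividing by it the logarithm of X charged over X left at the quarter point gives, as an estimate with J held at its charge, k = 0.165 M⁻¹ min⁻¹, for a rate k[X][J].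

In amber, J then decays pseudo-first-order at k[X]. With X held at its charge, Q at 14 min is 97.5 mM. The correction is the loss of X: using its mean, 551 mM, lowers Q to 93.6 mM, so my number is 15.6%.

The forecast, from the same runs, gives orders of 0.75 in X and 1.05 in J, and for amber 13.5%, lower than my number, citing “mild saturation in X”.

The amber flask gives 10.7%, or 63.9 mM of Q; near the ochre charge, the orders asked come out at 0.54 in X and 0.61 in J.

    X ⇌ G + Z (0.3138 min⁻¹, 0.06180 M⁻¹ min⁻¹)
    G + J → Q (0.4980 M⁻¹ min⁻¹)
    J + Z ⇌ JZ, settled at all times (8.270 M⁻¹)

Run backward, amber's Q gives k = 0.0851 M⁻¹ min⁻¹, a quarter product of 203 M·s, twice the earlier mean. In blue, with X and J charged equal, the earlier k puts Q at half of the X charged at 30.3 min; the blue run gets there at 23.4 min.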